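**Plan**

1. Ring numbering used below: C1 carries CH2OBz (C7) and, with C2, the epoxide; C3=C4 is the alkene; C5 carries OBz; C6 carries OH.
2. Cuts, in retrosynthetic order: the epoxide oxygen from C1/C2 (back to a C6-hydroxy-1,3-diene); C3=C4 re-masked as a vicinal bis-sulfone; the C6–O bond, with the alkene returned to C1=C6 and the C5 oxygen re-bridged onto C2; last, C2–C3 and C4–C5 together.
3. Enabling feature: C2–C1(C7)–C6–C5, with oxygen on the 1,4-related carbons C2 and C5, is a 3-substituted furan ring, and the bare CH=CH (C3, C4) between them is an acetylene; hence furan-3-ylmethyl benzoate plus an acetylene equivalent in a Diels–Alder reaction.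
4. Forward order: furan ring → [4+2] closes the six-membered carbocycle as a 7-oxabicyclo[2.2.1]heptene → the oxygen bridge is opened to the cyclohexene → loss of the two sulfinates gives the diene → the epoxide ring is closed last.
5. Stereochemistry: the bridge fixes C5–O; a chiral rhodium catalyst selects one enantiomer of the racemic adduct and puts the C6 oxygen anti to the bridge (trans to C5–O); C1 and C2 are set cis to C6–OH by hydroxyl-directed epoxidation.

Key step: step 2

Assumption: which enantiomer of adduct 5 is matched to the (S,R) ligand in step 3 cannot be predicted with certainty; the ligand enantiomer is chosen so that the (1S,4R,5R,6S) enantiomer of 5 is the one that reacts. The resolution uses at most half of 5.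

**Route**

Step 1
Reactants: 1 furan-3-ylmethanol; 2 benzoyl chloride
Product: 3 furan-3-ylmethyl benzoate
Conditions: BzCl, Et3N, DMAP (cat.), CH2Cl2, 0 °C to rt
Reagents that add atoms: benzoyl chloride, O=C(Cl)c1ccccc1
Why: O-acylation of a primary alcohol under nucleophilic catalysis should install the C7 benzoate that is kept to the end; no stereocentre is involved.

Step 2
Reactants: 3 furan-3-ylmethyl benzoate; 4 (Z)-1,2-bis(phenylsulfonyl)ethene
Product: 5 racemic [(1S*,4R*,5R*,6S*)-5,6-bis(phenylsulfonyl)-7-oxabicyclo[2.2.1]hept-2-en-2-yl]methyl benzoate (both sulfonyl groups exo, cis to each other)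
Conditions: toluene, 60 °C, sealed vessel, prolonged heating (thermodynamic control)
Reagents that add atoms: (Z)-1,2-bis(phenylsulfonyl)ethene, O=S(=O)(/C=C\S(=O)(=O)c1ccccc1)c1ccccc1
Why: Normal-demand Diels–Alder reaction between the furan diene of 3 (its α-carbons become C2 and C5, its β-carbons C1 and C6) and the doubly sulfonyl-activated alkene 4 (C3, C4), which stands in for acetylene; the closest known reaction type is the cycloaddition of furans to cis-1,2-bis(arylsulfonyl)ethenes. Both new C–C bonds (C2–C3 and C4–C5) form in one concerted suprafacial–suprafacial event that closes the six-membered carbocycle intermolecularly and leaves the furan oxygen as a one-atom bridge across C2 and C5. The bridgehead centres C2 and C5 are necessarily cis and arise as a racemate because neither partner is chiral, and C3 and C4 keep the cis relationship of the Z-alkene. The step needs the exo orientation of the two sulfonyl groups (syn to the oxygen bridge), so that the concave endo face of the remaining C1=C6 alkene stays open for step 3; running the reversible furan cycloaddition under thermodynamic control should secure this, the endo adduct reverting to 3 and 4. Regiochemistry is not an issue because 4 is symmetrical, and the sulfonyl groups are helpers that leave in step 6.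

Step 3
Reactants: 5 racemic exo,exo-bis-sulfone adduct; 6 4-methoxybenzyl alcohol
Product: 7 [(3S,4R,5R,6S)-5-hydroxy-6-[(4-methoxybenzyl)oxy]-3,4-bis(phenylsulfonyl)cyclohex-1-en-1-yl]methyl benzoate
Conditions: [Rh(COD)Cl]2 (cat.), (S)-1-[(R)-2-(diphenylphosphino)ferrocenyl]ethyldi-tert-butylphosphine (cat.), AgOTf then Bu4NI (cat.), 4-methoxybenzyl alcohol, THF, 80 °C, stopped near half conversion
Reagents that add atoms: 4-methoxybenzyl alcohol, COc1ccc(CO)cc1
Why: Rhodium-catalysed asymmetric ring opening of an oxabicyclic alkene (anti SN2′ addition of an alcohol) run as a kinetic resolution: the chiral monovalent rhodium complex should insert from the exo face into the allylic bridgehead C2–O bond of the matched enantiomer and the alcohol then attacks the unsubstituted allyl terminus C6 from the endo face, anti to the departing oxygen, which keeps the bridge configuration at C5–OH, sets C6–O trans to it and moves the alkene to C1=C2, whereas the mirror-image enantiomer would need attack at the fully substituted C1 and should remain (it can be returned to racemic 5 by thermal cycloreversion and re-addition).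

Step 4
Reactants: 7 hydroxy PMB ether; 2 benzoyl chloride
Product: 8 [(3S,4R,5R,6S)-5-(benzoyloxy)-6-[(4-methoxybenzyl)oxy]-3,4-bis(phenylsulfonyl)cyclohex-1-en-1-yl]methyl benzoate
Conditions: BzCl, pyridine, DMAP (cat.), CH2Cl2, 0 °C to rt
Reagents that add atoms: benzoyl chloride, O=C(Cl)c1ccccc1
Why: Acylation of the only free hydroxyl (C5–OH) places the second benzoate of the target; the weakly basic medium should not deprotonate the α-sulfonyl positions and no stereocentre is touched.

Step 5
Reactants: 8 dibenzoate PMB ether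
Product: 9 [(3S,4R,5R,6S)-5-(benzoyloxy)-6-hydroxy-3,4-bis(phenylsulfonyl)cyclohex-1-en-1-yl]methyl benzoate
Conditions: DDQ, CH2Cl2–pH 7 phosphate buffer, 0 °C to rt
Reagents that add atoms: none
Why: Oxidative cleavage of a 4-methoxybenzyl ether by DDQ (hydride abstraction, hydrolysis of the oxocarbenium ion) should free C6–OH while benzoates, sulfones and the isolated trisubstituted alkene are inert, the buffer guarding against acyl migration.

Step 6
Reactants: 9 hydroxy dibenzoate bis-sulfone
Product: 10 [(5S,6S)-5-(benzoyloxy)-6-hydroxycyclohexa-1,3-dien-1-yl]methyl benzoate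
Conditions: 5% Na/Hg, NaH2PO4, MeOH–THF, −20 °C
Reagents that add atoms: none
Why: Reductive elimination of a vicinal bis-sulfone (the unveiling step of the acetylene-equivalent tactic): electron transfer cleaves one C–S bond and the resulting β-sulfonyl radical or anion expels the second sulfinate to give C3=C4 whatever the configuration at C3 and C4, and the cold buffered medium should spare the esters and the C5/C6 centres.

Step 7
Reactants: 10 trans-hydroxy benzoate diene; 11 tert-butyl hydroperoxide
Product: 12 (−)-pipoxide, [(1R,2R,3S,6S)-3-(benzoyloxy)-2-hydroxy-7-oxabicyclo[4.1.0]hept-4-en-1-yl]methyl benzoate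
Conditions: VO(acac)2 (cat.), t-BuOOH (decane), CH2Cl2, 0 °C
Reagents that add atoms: tert-butyl hydroperoxide, CC(C)(C)OO
Why: Hydroxyl-directed epoxidation of an allylic alcohol: the vanadate ester of C6–OH should deliver oxygen to the adjacent, more electron-rich trisubstituted C1=C2 bond from the face of the hydroxyl, setting C1 and C2 cis to C6–OH and leaving the homoallylic C3=C4 bond (deactivated by the allylic benzoate) untouched.

**Compound list**

1 | furan-3-ylmethanol | OCc1ccoc1 | starting material
2 | benzoyl chloride | O=C(Cl)c1ccccc1 | starting material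
3 | furan-3-ylmethyl benzoate | O=C(OCc1ccoc1)c1ccccc1 | intermediate
4 | (Z)-1,2-bis(phenylsulfonyl)ethene | O=S(=O)(/C=C\S(=O)(=O)c1ccccc1)c1ccccc1 | starting material
5 | [(1S*,4R*,5R*,6S*)-5,6-bis(phenylsulfonyl)-7-oxabicyclo[2.2.1]hept-2-en-2-yl]methyl benzoate, exo,exo, racemate (SMILES shows the enantiomer consumed in step 3) | O=C(OCC1=C[C@H]2O[C@@H]1[C@H](S(=O)(=O)c1ccccc1)[C@@H]2S(=O)(=O)c1ccccc1)c1ccccc1 | intermediate
6 | 4-methoxybenzyl alcohol | COc1ccc(CO)cc1 | starting material
7 | [(3S,4R,5R,6S)-5-hydroxy-6-[(4-methoxybenzyl)oxy]-3,4-bis(phenylsulfonyl)cyclohex-1-en-1-yl]methyl benzoate | O=C(OCC1=C[C@H](S(=O)(=O)c2ccccc2)[C@H](S(=O)(=O)c2ccccc2)[C@H](O)[C@H]1OCc1ccc(OC)cc1)c1ccccc1 | intermediate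
8 | [(3S,4R,5R,6S)-5-(benzoyloxy)-6-[(4-methoxybenzyl)oxy]-3,4-bis(phenylsulfonyl)cyclohex-1-en-1-yl]methyl benzoate | O=C(OCC1=C[C@H](S(=O)(=O)c2ccccc2)[C@H](S(=O)(=O)c2ccccc2)[C@H](OC(=O)c2ccccc2)[C@H]1OCc1ccc(OC)cc1)c1ccccc1 | intermediate
9 | [(3S,4R,5R,6S)-5-(benzoyloxy)-6-hydroxy-3,4-bis(phenylsulfonyl)cyclohex-1-en-1-yl]methyl benzoate | O=C(OCC1=C[C@H](S(=O)(=O)c2ccccc2)[C@H](S(=O)(=O)c2ccccc2)[C@H](OC(=O)c2ccccc2)[C@H]1O)c1ccccc1 | intermediate
10 | [(5S,6S)-5-(benzoyloxy)-6-hydroxycyclohexa-1,3-dien-1-yl]methyl benzoate | O=C(OCC1=CC=C[C@H](OC(=O)c2ccccc2)[C@H]1O)c1ccccc1 | intermediate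
11 | tert-butyl hydroperoxide | CC(C)(C)OO | starting material
12 | (−)-pipoxide, [(1R,2R,3S,6S)-3-(benzoyloxy)-2-hydroxy-7-oxabicyclo[4.1.0]hept-4-en-1-yl]methyl benzoate | O=C(OC[C@]12O[C@H]1C=C[C@H](OC(=O)c1ccccc1)[C@H]2O)c1ccccc1 | target

**Count and risks**

Total step count: 7. Longest linear sequence: 7 steps, from furan-3-ylmethanol.

Steps most likely to fail:

Step 3. The chiral catalyst may discriminate the two enantiomers of 5 poorly, or the mismatched enantiomer may be opened at C1, so that 7 is not enantiomerically pure. Fallback (resolution through covalent diastereomers instead of catalyst control), setting out from 5 and returning at 9: racemic 5 is opened with an achiral catalyst ([Rh(COD)Cl]2, 1,1′-bis(diphenylphosphino)ferrocene, Et3N, THF, 80 °C) using (S)-2-methoxy-2-phenylacetic acid as the oxygen nucleophile, a known carboxylic acid variant of the same anti SN2′ opening. Regiochemistry is then substrate-controlled (attack at the unsubstituted C6), and the two enantiomers of 5 should give the diastereomeric esters [(3S,4R,5R,6S)-5-hydroxy-6-{[(2S)-2-methoxy-2-phenylacetyl]oxy}-3,4-bis(phenylsulfonyl)cyclohex-1-en-1-yl]methyl benzoate F1 and its (3R,4S,5S,6R) diastereomer F2, which are separated by chromatography or crystallisation. F1 is benzoylated at C5–OH (BzCl, pyridine) to the C5 benzoate of F1, [(3S,4R,5R,6S)-5-(benzoyloxy)-6-{[(2S)-2-methoxy-2-phenylacetyl]oxy}-3,4-bis(phenylsulfonyl)cyclohex-1-en-1-yl]methyl benzoate F3. The α-methoxy ester, far more labile than a benzoate, is then removed selectively (Yb(OTf)3, MeOH, rt), which gives 9 in the same number of steps.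

Step 6. Electron transfer may cleave the allylic or dienylic benzoates, or the C5 benzoate may migrate to the free C6–OH in the basic medium. Fallback (unveil the alkene before the secondary benzoate and the free hydroxyl exist), setting out from 7 and returning at 10: the sodium amalgam reduction is carried out on 7 to give [(5S,6S)-5-hydroxy-6-[(4-methoxybenzyl)oxy]cyclohexa-1,3-dien-1-yl]methyl benzoate F4. C5–OH is benzoylated (BzCl, pyridine) to [(5S,6S)-5-(benzoyloxy)-6-[(4-methoxybenzyl)oxy]cyclohexa-1,3-dien-1-yl]methyl benzoate F5, and the ether is cleaved last with DDQ in buffered CH2Cl2 at low temperature, where ether oxidation should outrun dehydrogenation of the diene, to give 10.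

Step 7. The vanadium catalyst may oxidise the dienol to the dienone, followed by aromatisation, or oxygen may be transferred to C3=C4. Fallback (build the epoxide from dioxygen instead of directed peroxide transfer), setting out from 10 and returning at 12: sensitised photo-oxygenation (O2, tetraphenylporphyrin, hν, CH2Cl2, −20 °C) should add singlet oxygen across C1 and C4 on the face of the hydrogen-bonding C6–OH, away from the C5 benzoate, giving the endoperoxide [(1R,4R,7R,8R)-7-(benzoyloxy)-8-hydroxy-2,3-dioxabicyclo[2.2.2]oct-5-en-1-yl]methyl benzoate F6. P(OMe)3 then attacks the less hindered peroxide oxygen on C4 and the C1 alkoxide closes onto C2 in a syn SN2′ displacement with shift of the alkene to C3=C4, a known deoxygenative rearrangement of unsaturated endoperoxides to diene monoepoxides, which gives 12.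

**Further compounds**

F1 | step 3 | [(3S,4R,5R,6S)-5-hydroxy-6-{[(2S)-2-methoxy-2-phenylacetyl]oxy}-3,4-bis(phenylsulfonyl)cyclohex-1-en-1-yl]methyl benzoate | O=C(OCC1=C[C@H](S(=O)(=O)c2ccccc2)[C@H](S(=O)(=O)c2ccccc2)[C@H](O)[C@H]1OC(=O)[C@@H](OC)c1ccccc1)c1ccccc1
F2 | step 3 | [(3R,4S,5S,6R)-5-hydroxy-6-{[(2S)-2-methoxy-2-phenylacetyl]oxy}-3,4-bis(phenylsulfonyl)cyclohex-1-en-1-yl]methyl benzoate | O=C(OCC1=C[C@@H](S(=O)(=O)c2ccccc2)[C@@H](S(=O)(=O)c2ccccc2)[C@@H](O)[C@@H]1OC(=O)[C@@H](OC)c1ccccc1)c1ccccc1
F3 | step 3 | [(3S,4R,5R,6S)-5-(benzoyloxy)-6-{[(2S)-2-methoxy-2-phenylacetyl]oxy}-3,4-bis(phenylsulfonyl)cyclohex-1-en-1-yl]methyl benzoate | O=C(OCC1=C[C@H](S(=O)(=O)c2ccccc2)[C@H](S(=O)(=O)c2ccccc2)[C@H](OC(=O)c2ccccc2)[C@H]1OC(=O)[C@@H](OC)c1ccccc1)c1ccccc1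
F4 | step 6 | [(5S,6S)-5-hydroxy-6-[(4-methoxybenzyl)oxy]cyclohexa-1,3-dien-1-yl]methyl benzoate | O=C(OCC1=CC=C[C@H](O)[C@H]1OCc1ccc(OC)cc1)c1ccccc1
F5 | step 6 | [(5S,6S)-5-(benzoyloxy)-6-[(4-methoxybenzyl)oxy]cyclohexa-1,3-dien-1-yl]methyl benzoate | O=C(OCC1=CC=C[C@H](OC(=O)c2ccccc2)[C@H]1OCc1ccc(OC)cc1)c1ccccc1
F6 | step 7 | [(1R,4R,7R,8R)-7-(benzoyloxy)-8-hydroxy-2,3-dioxabicyclo[2.2.2]oct-5-en-1-yl]methyl benzoate | O=C(OC[C@]12OO[C@H](C=C1)[C@H](OC(=O)c1ccccc1)[C@H]2O)c1ccccc1
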